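The route rests on two C–C disconnections at the flavanone C ring: C3–C8'' (Pinhey ligand coupling of an 8-flavonyl lead(IV) reagent with a β-keto ester) and C2–aryl (Pd-catalysed enantioselective conjugate arylation). Both need an ester at C3, and the key step supplies it while making the ring: a rhodium carbenoid from tert-butyl bromodiazoacetate inserts one carbon into the C2=C3 enol ether bond of an achiral 3-silyloxybenzofuran, so the five-membered ring O1–C2–C3–C3a–C7a grows into the six-membered pyranone ring. The step exploits that C3 is the single ring carbon between C2 (on O1) and the C4 carbonyl. C2 is set afterwards; C3 equilibrates to trans once the ester leaves.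

Key step: step 4

Remark on the chemistry: hydrogen sulfates 22 and 23 are written as free acids; they would be handled as pyridinium or sodium salts and 23 freed by H+ ion exchange after step 15; in step 5 the PyOx antipode that gives 2R is used ((S) is expected by analogy with the parent chromone).

Step 1
Reactants: 1 4,6-dihydroxy-1-benzofuran-3(2H)-one
Product: 2 4,6-bis(benzyloxy)-1-benzofuran-3(2H)-one
Conditions: BnBr, K2CO3, DMF, rt to 50 °C
Reagents that add atoms: benzyl bromide, BrCc1ccccc1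
Why: Williamson etherification of both phenols; with carbonate the phenoxides should react ahead of the C2 methylene, so O-benzylation should dominate.

Step 2
Reactants: 2 4,6-bis(benzyloxy)-1-benzofuran-3(2H)-one
Product: 3 4,6-bis(benzyloxy)-3-[(tert-butyldimethylsilyl)oxy]-1-benzofuran
Conditions: TBSOTf, Et3N, CH2Cl2, 0 °C
Reagents that add atoms: tert-butyldimethylsilyl trifluoromethanesulfonate, CC(C)(C)[Si](C)(C)OS(=O)(=O)C(F)(F)F
Why: O-silylation under soft enolisation (silyl enol ether formation) should give the aromatic 3-silyloxybenzofuran, which exposes C2=C3 as an electron-rich enol ether bond.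

Step 3
Reactants: 4 tert-butyl diazoacetate
Product: 5 tert-butyl bromo(diazo)acetate
Conditions: NBS, DBU, CH2Cl2, 0 °C, short cold silica plug, used at once as a solution
Reagents that add atoms: N-bromosuccinimide, O=C1CCC(=O)N1Br
Why: Electrophilic bromination of the diazo carbon (halodiazoacetate formation with NBS/DBU) should give the unstable bromodiazo ester, which is not stored.

Step 4
Reactants: 3 4,6-bis(benzyloxy)-3-[(tert-butyldimethylsilyl)oxy]-1-benzofuran, 5 tert-butyl bromo(diazo)acetate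
Product: 8 tert-butyl 5,7-bis(benzyloxy)-4-oxo-4H-chromene-3-carboxylate, via bromocyclopropane adduct 6 (not isolated), via 4-silyloxychromenylium bromide 7 (not isolated)
Conditions: Rh2(esp)2 (1 mol%), CH2Cl2, 0 °C to rt; aq. NaHCO3 work-up
Reagents that add atoms: none
Why: The Rh(II) carbenoid from 5 should add across the C2=C3 enol ether bond of 3, by far its most electron-rich π bond, to give bromocyclopropane 6 (concerted [2+1] cyclopropanation, ester expected exo and bromine endo); ionisation of bromide with disrotatory opening of the shared C2–C3 bond (cyclopropyl-to-allyl cation electrocyclic ring opening) then enlarges the five-membered ring to the aromatic 4-silyloxybenzopyrylium 7, and bromide removes the silyl group to leave chromone 8. The closest known reactions are the halodiazoacetate cyclopropanation–ring expansion of indoles to quinoline-3-carboxylates and the dihalocarbene ring enlargement of silyl enol ethers (Ciamician–Dennstedt type). The three-membered ring closes by [2+1] cycloaddition, and the six-membered ring arises by electrocyclic opening of the fusion bond, not by a cyclisation. No stereocentre survives, since 6 is racemic and both its ring-fusion centres become sp2. The step needs cyclopropanation of the furan bond in preference to the benzyloxy arenes, which the silyl enol ether polarisation should secure, and cleavage of C2–C3 instead of the donor–acceptor C3–C(CO2tBu) bond, which the leaving bromide between two oxygen-bearing termini and the aromaticity of 7 should secure.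

Step 5
Reactants: 8 tert-butyl 5,7-bis(benzyloxy)-4-oxo-4H-chromene-3-carboxylate, 9 [4-(benzyloxy)phenyl]boronic acid
Product: 10 tert-butyl (2R,3S)-5,7-bis(benzyloxy)-2-[4-(benzyloxy)phenyl]-4-oxochromane-3-carboxylate
Conditions: Pd(OCOCF3)2 (5 mol%), (S)-t-BuPyOx (6 mol%), NH4PF6, H2O, ClCH2CH2Cl, 60 °C
Reagents that add atoms: none
Why: Pd(II)/PyOx-catalysed asymmetric conjugate addition of the arylboronic acid (Hayashi–Miyaura type, base-free) should deliver the aryl group to one face of C2 under ligand control to set 2R, while C3 is an enolisable β-keto ester centre that settles trans.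

Step 6
Reactants: 11 1-(2,4,6-trihydroxyphenyl)ethanone
Product: 12 1-[2,6-dihydroxy-4-(methoxymethoxy)phenyl]ethanone
Conditions: MOMCl (1.05 equiv), K2CO3, acetone, 0 °C to rt
Reagents that add atoms: chloromethyl methyl ether, COCCl
Why: Williamson alkylation with one equivalent of MOMCl should take the 4-OH, the only hydroxyl not hydrogen-bonded to the acetyl group and the most acidic one.

Step 7
Reactants: 12 1-[2,6-dihydroxy-4-(methoxymethoxy)phenyl]ethanone
Product: 13 1-[2-(benzyloxy)-6-hydroxy-4-(methoxymethoxy)phenyl]ethanone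
Conditions: BnBr (1.05 equiv), K2CO3, acetone, reflux
Reagents that add atoms: benzyl bromide, BrCc1ccccc1
Why: Williamson monobenzylation: the two hydroxyls are equivalent, and after the first alkylation the last one is held in a hydrogen bond to the carbonyl and should stay free.

Step 8
Reactants: 13 1-[2-(benzyloxy)-6-hydroxy-4-(methoxymethoxy)phenyl]ethanone, 14 3,4-bis(benzyloxy)benzaldehyde
Product: 15 (2E)-1-[2-(benzyloxy)-6-hydroxy-4-(methoxymethoxy)phenyl]-3-[3,4-bis(benzyloxy)phenyl]prop-2-en-1-one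
Conditions: KOH, EtOH, rt
Reagents that add atoms: none
Why: Claisen–Schmidt aldol condensation should give the E-chalcone; MOM and benzyl ethers are stable to alkali.

Step 9
Reactants: 15 (2E)-1-[2-(benzyloxy)-6-hydroxy-4-(methoxymethoxy)phenyl]-3-[3,4-bis(benzyloxy)phenyl]prop-2-en-1-one
Product: 16 5-(benzyloxy)-2-[3,4-bis(benzyloxy)phenyl]-7-(methoxymethoxy)-4H-chromen-4-one
Conditions: I2 (10 mol%), DMSO, 120 °C
Reagents that add atoms: none
Why: Iodine-catalysed oxidative cyclisation in DMSO (oxa-Michael addition, then dehydrogenation) should give the flavone, and the unchelated MOM ether should survive catalytic iodine.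

Step 10
Reactants: 16 5-(benzyloxy)-2-[3,4-bis(benzyloxy)phenyl]-7-(methoxymethoxy)-4H-chromen-4-one
Product: 17 5-(benzyloxy)-2-[3,4-bis(benzyloxy)phenyl]-8-iodo-7-(methoxymethoxy)-4H-chromen-4-one
Conditions: I2, CF3CO2Ag, CH2Cl2, 0 °C
Reagents that add atoms: iodine, II
Why: Electrophilic aromatic iodination: with O5 alkylated, 5,7-dialkoxyflavones should react at C8 (para to the 5-alkoxy group, ortho to O7 and O1) and not at the more crowded C6.

Step 11
Reactants: 17 5-(benzyloxy)-2-[3,4-bis(benzyloxy)phenyl]-8-iodo-7-(methoxymethoxy)-4H-chromen-4-one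
Product: 18 5-(benzyloxy)-2-[3,4-bis(benzyloxy)phenyl]-7-(methoxymethoxy)-8-(tributylstannyl)-4H-chromen-4-one
Conditions: (Bu3Sn)2, Pd(PPh3)4 (5 mol%), toluene, 110 °C
Reagents that add atoms: hexabutylditin, CCCC[Sn](CCCC)(CCCC)[Sn](CCCC)(CCCC)CCCC
Why: Pd(0)-catalysed stannylation of the aryl iodide with a distannane should tolerate the flavone carbonyl, which an aryllithium or Grignard route would not.

Step 12
Reactants: 18 5-(benzyloxy)-2-[3,4-bis(benzyloxy)phenyl]-7-(methoxymethoxy)-8-(tributylstannyl)-4H-chromen-4-one, 10 tert-butyl (2R,3S)-5,7-bis(benzyloxy)-2-[4-(benzyloxy)phenyl]-4-oxochromane-3-carboxylate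
Product: 20 tert-butyl (2S,3R)-5,7-bis(benzyloxy)-2-[4-(benzyloxy)phenyl]-3-{5-(benzyloxy)-2-[3,4-bis(benzyloxy)phenyl]-7-(methoxymethoxy)-4-oxo-4H-chromen-8-yl}-4-oxochromane-3-carboxylate, via aryllead triacetate 19 (not isolated)
Conditions: 18, Pb(OAc)4, Hg(OCOCF3)2 (cat.), CHCl3, 40 °C; then 10, pyridine, CHCl3, 40 °C
Reagents that add atoms: none
Why: Hg(II)-catalysed tin–lead exchange gives aryllead triacetate 19, which should arylate the β-keto ester carbon of 10 by Pinhey ligand coupling, a reaction known for 2,6-dioxygenated aryl groups and crowded quaternary centres; the aryl group should enter anti to the C2 aryl, C2 is not touched (its descriptor changes to S only because C3 now outranks the aryl carbon) and C3 can no longer enolise.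

Step 13
Reactants: 20 tert-butyl (2S,3R)-5,7-bis(benzyloxy)-2-[4-(benzyloxy)phenyl]-3-{5-(benzyloxy)-2-[3,4-bis(benzyloxy)phenyl]-7-(methoxymethoxy)-4-oxo-4H-chromen-8-yl}-4-oxochromane-3-carboxylate
Product: 21 (2R,3S)-5,7-bis(benzyloxy)-2-[4-(benzyloxy)phenyl]-3-{5-(benzyloxy)-2-[3,4-bis(benzyloxy)phenyl]-7-hydroxy-4-oxo-4H-chromen-8-yl}chroman-4-one
Conditions: TFA–CH2Cl2–H2O, anisole, 0 °C to 40 °C
Reagents that add atoms: none
Why: Acidolysis of the tert-butyl ester, decarboxylation of the β-keto acid and acetal cleavage of the MOM ether run in one pot; the enol formed on decarboxylation ketonises and equilibrates under acid to the trans (2R,3S) ketone, while C2 is configurationally stable in acid.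

Step 14
Reactants: 21 (2R,3S)-5,7-bis(benzyloxy)-2-[4-(benzyloxy)phenyl]-3-{5-(benzyloxy)-2-[3,4-bis(benzyloxy)phenyl]-7-hydroxy-4-oxo-4H-chromen-8-yl}chroman-4-one
Product: 22 5-(benzyloxy)-2-[3,4-bis(benzyloxy)phenyl]-8-{(2R,3S)-5,7-bis(benzyloxy)-2-[4-(benzyloxy)phenyl]-4-oxochroman-3-yl}-4-oxo-4H-chromen-7-yl hydrogen sulfate
Conditions: SO3·pyridine (6 equiv), pyridine, rt to 40 °C
Reagents that add atoms: sulfur trioxide pyridine complex, [O-]S(=O)(=O)[n+]1ccccc1
Why: O-sulfation with SO3·pyridine: the 7''-OH is the only free hydroxyl, so the position of the sulfate is fixed by the protecting-group pattern.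

Step 15
Reactants: 22 5-(benzyloxy)-2-[3,4-bis(benzyloxy)phenyl]-8-{(2R,3S)-5,7-bis(benzyloxy)-2-[4-(benzyloxy)phenyl]-4-oxochroman-3-yl}-4-oxo-4H-chromen-7-yl hydrogen sulfate
Product: 23 8-[(2R,3S)-5,7-dihydroxy-2-(4-hydroxyphenyl)-4-oxochroman-3-yl]-2-(3,4-dihydroxyphenyl)-5-hydroxy-4-oxo-4H-chromen-7-yl hydrogen sulfate
Conditions: H2 (1 atm), Pd/C, THF–MeOH, rt; then Dowex 50 (H+), 0 °C
Reagents that add atoms: none
Why: Hydrogenolysis of the six benzyl ethers; aryl sulfate monoesters, the flavanone carbonyl and the flavone double bond should survive Pd/C at 1 atm, and the neutral medium leaves C2 and C3 untouched.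

Compound list
1 | 4,6-dihydroxy-1-benzofuran-3(2H)-one | O=C1COc2cc(O)cc(O)c12 | starting material
2 | 4,6-bis(benzyloxy)-1-benzofuran-3(2H)-one | O=C1COc2cc(OCc3ccccc3)cc(OCc3ccccc3)c12 | intermediate
3 | 4,6-bis(benzyloxy)-3-[(tert-butyldimethylsilyl)oxy]-1-benzofuran | CC(C)(C)[Si](C)(C)Oc1coc2cc(OCc3ccccc3)cc(OCc3ccccc3)c12 | intermediate
4 | tert-butyl diazoacetate | CC(C)(C)OC(=O)C=[N+]=[N-] | starting material
5 | tert-butyl bromo(diazo)acetate | CC(C)(C)OC(=O)C(Br)=[N+]=[N-] | intermediate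
6 | bromocyclopropane adduct (racemic): cyclopropane fused to the C2–C3 bond of 3, the new carbon carrying Br and CO2tBu | CC(C)(C)OC(=O)C1(Br)C2Oc3cc(OCc4ccccc4)cc(OCc4ccccc4)c3C12O[Si](C)(C)C(C)(C)C | intermediate
7 | 5,7-bis(benzyloxy)-3-(tert-butoxycarbonyl)-4-[(tert-butyldimethylsilyl)oxy]chromenylium bromide | CC(C)(C)OC(=O)c1c[o+]c2cc(OCc3ccccc3)cc(OCc3ccccc3)c2c1O[Si](C)(C)C(C)(C)C.[Br-] | intermediate
8 | tert-butyl 5,7-bis(benzyloxy)-4-oxo-4H-chromene-3-carboxylate | CC(C)(C)OC(=O)c1coc2cc(OCc3ccccc3)cc(OCc3ccccc3)c2c1=O | intermediate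
9 | [4-(benzyloxy)phenyl]boronic acid | OB(O)c1ccc(OCc2ccccc2)cc1 | starting material
10 | tert-butyl (2R,3S)-5,7-bis(benzyloxy)-2-[4-(benzyloxy)phenyl]-4-oxochromane-3-carboxylate (trans keto form drawn; C3 labile) | O=C1c2c(OCc3ccccc3)cc(OCc3ccccc3)cc2O[C@@H](c2ccc(OCc3ccccc3)cc2)[C@@H]1C(=O)OC(C)(C)C | intermediate
11 | 1-(2,4,6-trihydroxyphenyl)ethanone | CC(=O)c1c(O)cc(O)cc1O | starting material
12 | 1-[2,6-dihydroxy-4-(methoxymethoxy)phenyl]ethanone | CC(=O)c1c(O)cc(OCOC)cc1O | intermediate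
13 | 1-[2-(benzyloxy)-6-hydroxy-4-(methoxymethoxy)phenyl]ethanone | CC(=O)c1c(O)cc(OCOC)cc1OCc1ccccc1 | intermediate
14 | 3,4-bis(benzyloxy)benzaldehyde | O=Cc1ccc(OCc2ccccc2)c(OCc2ccccc2)c1 | starting material
15 | (2E)-1-[2-(benzyloxy)-6-hydroxy-4-(methoxymethoxy)phenyl]-3-[3,4-bis(benzyloxy)phenyl]prop-2-en-1-one | O=C(/C=C/c1ccc(OCc2ccccc2)c(OCc2ccccc2)c1)c1c(O)cc(OCOC)cc1OCc1ccccc1 | intermediate
16 | 5-(benzyloxy)-2-[3,4-bis(benzyloxy)phenyl]-7-(methoxymethoxy)-4H-chromen-4-one | O=c1cc(-c2ccc(OCc3ccccc3)c(OCc3ccccc3)c2)oc2cc(OCOC)cc(OCc3ccccc3)c12 | intermediate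
17 | 5-(benzyloxy)-2-[3,4-bis(benzyloxy)phenyl]-8-iodo-7-(methoxymethoxy)-4H-chromen-4-one | O=c1cc(-c2ccc(OCc3ccccc3)c(OCc3ccccc3)c2)oc2c(I)c(OCOC)cc(OCc3ccccc3)c12 | intermediate
18 | 5-(benzyloxy)-2-[3,4-bis(benzyloxy)phenyl]-7-(methoxymethoxy)-8-(tributylstannyl)-4H-chromen-4-one | CCCC[Sn](CCCC)(CCCC)c1c(OCOC)cc(OCc2ccccc2)c2c(=O)cc(-c3ccc(OCc4ccccc4)c(OCc4ccccc4)c3)oc12 | intermediate
19 | {5-(benzyloxy)-2-[3,4-bis(benzyloxy)phenyl]-7-(methoxymethoxy)-4-oxo-4H-chromen-8-yl}lead triacetate | CC(=O)O[Pb](OC(C)=O)(OC(C)=O)c1c(OCOC)cc(OCc2ccccc2)c2c(=O)cc(-c3ccc(OCc4ccccc4)c(OCc4ccccc4)c3)oc12 | intermediate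
20 | tert-butyl (2S,3R)-5,7-bis(benzyloxy)-2-[4-(benzyloxy)phenyl]-3-{5-(benzyloxy)-2-[3,4-bis(benzyloxy)phenyl]-7-(methoxymethoxy)-4-oxo-4H-chromen-8-yl}-4-oxochromane-3-carboxylate (flavonyl group trans to the C2 aryl) | O=C1c2c(OCc3ccccc3)cc(OCc3ccccc3)cc2O[C@@H](c2ccc(OCc3ccccc3)cc2)[C@]1(C(=O)OC(C)(C)C)c1c(OCOC)cc(OCc2ccccc2)c2c(=O)cc(-c3ccc(OCc4ccccc4)c(OCc4ccccc4)c3)oc12 | intermediate
21 | (2R,3S)-5,7-bis(benzyloxy)-2-[4-(benzyloxy)phenyl]-3-{5-(benzyloxy)-2-[3,4-bis(benzyloxy)phenyl]-7-hydroxy-4-oxo-4H-chromen-8-yl}chroman-4-one | O=C1c2c(OCc3ccccc3)cc(OCc3ccccc3)cc2O[C@@H](c2ccc(OCc3ccccc3)cc2)[C@@H]1c1c(O)cc(OCc2ccccc2)c2c(=O)cc(-c3ccc(OCc4ccccc4)c(OCc4ccccc4)c3)oc12 | intermediate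
22 | 5-(benzyloxy)-2-[3,4-bis(benzyloxy)phenyl]-8-{(2R,3S)-5,7-bis(benzyloxy)-2-[4-(benzyloxy)phenyl]-4-oxochroman-3-yl}-4-oxo-4H-chromen-7-yl hydrogen sulfate | O=C1c2c(OCc3ccccc3)cc(OCc3ccccc3)cc2O[C@@H](c2ccc(OCc3ccccc3)cc2)[C@@H]1c1c(OS(=O)(=O)O)cc(OCc2ccccc2)c2c(=O)cc(-c3ccc(OCc4ccccc4)c(OCc4ccccc4)c3)oc12 | intermediate
23 | 8-[(2R,3S)-5,7-dihydroxy-2-(4-hydroxyphenyl)-4-oxochroman-3-yl]-2-(3,4-dihydroxyphenyl)-5-hydroxy-4-oxo-4H-chromen-7-yl hydrogen sulfate | O=C1c2c(O)cc(O)cc2O[C@@H](c2ccc(O)cc2)[C@@H]1c1c(OS(=O)(=O)O)cc(O)c2c(=O)cc(-c3ccc(O)c(O)c3)oc12 | target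

Total step count: 15. Longest linear sequence: 10 steps (11 to 23, steps 6 to 15).

Steps most likely to fail

Step 12. Ligand coupling at C3, which lies between the C2 aryl group, the ester and the peri 5-benzyloxy group, may stall for steric reasons. While 10 waits in pyridine it may also lose its C2 configuration by ring opening and reclosure through the enolate. The fallback sets out from 10 and comes back at 21. Acidolysis and decarboxylation of 10 (TFA, CH2Cl2) should give (2R)-5,7-bis(benzyloxy)-2-[4-(benzyloxy)phenyl]chroman-4-one F1. O-Silylation (TMSOTf, Et3N, CH2Cl2, 0 °C) should give its trimethylsilyl enol ether F2. Palladium-catalysed α-arylation of F2 with iodide 17 (Pd(dba)2, P(t-Bu)3, Bu3SnF, toluene, 80 °C) should give the 7''-O-MOM ether of 21, F3, trans after equilibration. MOM cleavage (HCl, MeOH) then gives 21.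

Step 4. The carbenoid may attack C2 and the resulting zwitterion may collapse with desilylation to a C2-alkylated benzofuranone without ring enlargement, or the carbenoid may be consumed by the benzyloxy arenes. The fallback sets out from 3 and comes back at 8, and keeps the one-carbon ring enlargement. Free dibromocarbene (CHBr3, KOt-Bu, hexane, 0 °C) should give the gem-dibromocyclopropane F4. On warming, F4 should open with loss of the silyl bromide to 5,7-bis(benzyloxy)-3-bromo-4H-chromen-4-one F5. Bromine–magnesium exchange (i-PrMgCl·LiCl, THF, −40 °C) should give (5,7-bis(benzyloxy)-4-oxo-4H-chromen-3-yl)magnesium chloride F6, which is quenched with Boc2O to give 8.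

Step 5. Insertion of the 3-substituted enone into the aryl–palladium bond may be slow, and the β-keto ester product may lose enantiomeric purity by retro-oxa-Michael ring opening and reclosure. The fallback sets out from 8 and comes back at 10. Acidolysis (TFA, CH2Cl2) should give 5,7-bis(benzyloxy)-4-oxo-4H-chromene-3-carboxylic acid F7. Protodecarboxylation (Ag2CO3 cat., AcOH, DMSO, 120 °C) should give 5,7-bis(benzyloxy)-4H-chromen-4-one F8. The same Pd/PyOx conjugate addition of 9, which is established for unsubstituted chromones, should give (2R)-5,7-bis(benzyloxy)-2-[4-(benzyloxy)phenyl]chroman-4-one F9 (the same compound as F1). C-Acylation of its lithium enolate (LiHMDS, THF, −78 °C; tert-butyl 1H-imidazole-1-carboxylate) then gives 10.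

Further compounds
F1 | step 12 | (2R)-5,7-bis(benzyloxy)-2-[4-(benzyloxy)phenyl]chroman-4-one | O=C1C[C@H](c2ccc(OCc3ccccc3)cc2)Oc2cc(OCc3ccccc3)cc(OCc3ccccc3)c12
F2 | step 12 | {(2R)-5,7-bis(benzyloxy)-2-[4-(benzyloxy)phenyl]-2H-chromen-4-yl}oxy(trimethyl)silane | C[Si](C)(C)OC1=C[C@H](c2ccc(OCc3ccccc3)cc2)Oc2cc(OCc3ccccc3)cc(OCc3ccccc3)c12
F3 | step 12 | (2R,3S)-5,7-bis(benzyloxy)-2-[4-(benzyloxy)phenyl]-3-{5-(benzyloxy)-2-[3,4-bis(benzyloxy)phenyl]-7-(methoxymethoxy)-4-oxo-4H-chromen-8-yl}chroman-4-one | O=C1c2c(OCc3ccccc3)cc(OCc3ccccc3)cc2O[C@@H](c2ccc(OCc3ccccc3)cc2)[C@@H]1c1c(OCOC)cc(OCc2ccccc2)c2c(=O)cc(-c3ccc(OCc4ccccc4)c(OCc4ccccc4)c3)oc12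
F4 | step 4 | gem-dibromocyclopropane fused to the C2–C3 bond of 3 (racemic) | BrC1(Br)C2Oc3cc(OCc4ccccc4)cc(OCc4ccccc4)c3C12O[Si](C)(C)C(C)(C)C
F5 | step 4 | 5,7-bis(benzyloxy)-3-bromo-4H-chromen-4-one | O=c1c(Br)coc2cc(OCc3ccccc3)cc(OCc3ccccc3)c12
F6 | step 4 | (5,7-bis(benzyloxy)-4-oxo-4H-chromen-3-yl)magnesium chloride | O=c1c([Mg]Cl)coc2cc(OCc3ccccc3)cc(OCc3ccccc3)c12
F7 | step 5 | 5,7-bis(benzyloxy)-4-oxo-4H-chromene-3-carboxylic acid | OC(=O)c1coc2cc(OCc3ccccc3)cc(OCc3ccccc3)c2c1=O
F8 | step 5 | 5,7-bis(benzyloxy)-4H-chromen-4-one | O=c1ccoc2cc(OCc3ccccc3)cc(OCc3ccccc3)c12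
F9 | step 5 | (2R)-5,7-bis(benzyloxy)-2-[4-(benzyloxy)phenyl]chroman-4-one | O=C1C[C@H](c2ccc(OCc3ccccc3)cc2)Oc2cc(OCc3ccccc3)cc(OCc3ccccc3)c12
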